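**Retrosynthetic overview**

1. The target comes from global desilylation and ester reduction of a 2,3-trans benzodioxane enoate. The bond from C1 of ring A (syringyl ring) to C3 of ring C (dioxane ring) is made by a nickel-catalysed radical Negishi coupling of a C3 bromide with an arylzinc.
2. Enabling feature: C3 of ring C is bonded to ring oxygen O4, so at the lactol oxidation level it is an anomeric-type carbon whose C3–Br bond gives an O4-stabilised radical. The neighbouring C2 stereocentre steers the new bond trans, and both C3 epimers converge.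
3. The C3 bromide comes from a C3 acetate, and this from a ring C lactone (C3 at the carboxyl level) by one hydride addition. The side chain is carried as a methyl enoate (Wittig early, reduction late).
4. The lactone comes from Mitsunobu inversion of a 3-O-silyl (R)-glycerate by the more acidic phenol (O1–H, para to CHO) of 3,4-dihydroxy-5-methoxybenzaldehyde, then lactonisation onto O4–H. This sets C2 (S) and the O1/O4 regiochemistry.
5. Ring order: ring A and ring B (benzo ring) are bought; ring C is the only ring made (O1–C2 first, then O4–C3), before the key step.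

Key step: step 6

Remark: the locants used for all intermediates are those of the 2,3-dihydro-1,4-benzodioxine core as defined here (O1, C2 bearing the CH2O group, C3 bearing the aryl group, O4, C6 side chain, C8 methoxy), also where a systematic name would number the ring differently.

**Route**

Step 1
Reactants: 1 methyl (2R)-2,3-dihydroxypropanoate (methyl D-glycerate)
Product: 2 methyl (2R)-3-[(tert-butyldiphenylsilyl)oxy]-2-hydroxypropanoate
Conditions: TBDPSCl, imidazole, CH2Cl2, 0 °C
Reagents that add atoms: tert-butyl(chloro)diphenylsilane (TBDPSCl), CC(C)(C)[Si](Cl)(c1ccccc1)c1ccccc1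
Why: Silyl ether formation: the bulky silyl chloride should react only at the primary hydroxyl and leave the secondary hydroxyl free for the next step, with the stereocentre untouched.

Step 2
Reactants: 2 methyl (2R)-3-[(tert-butyldiphenylsilyl)oxy]-2-hydroxypropanoate; 3 3,4-dihydroxy-5-methoxybenzaldehyde
Product: 5 (2S)-2-{[(tert-butyldiphenylsilyl)oxy]methyl}-8-methoxy-3-oxo-2,3-dihydro-1,4-benzodioxine-6-carbaldehyde (ring C lactone aldehyde), via open-chain aryl ether 4 (not isolated)
Conditions: PPh3, DIAD, THF, 0 °C to rt; then CSA (cat.), 4 Å MS, toluene, 60 °C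
Reagents that add atoms: none
Why: Mitsunobu reaction followed by acid-catalysed lactonisation: the more acidic phenol of 3 (O1–H, para to the formyl group) should be the one that displaces the activated secondary alcohol of 2, with inversion, which sets C2 as S, and the neighbouring phenol O4–H then closes ring C by 6-exo-trig acyl substitution at the methyl ester.

Step 3
Reactants: 5 ring C lactone aldehyde
Product: 6 methyl (E)-3-[(2S)-2-{[(tert-butyldiphenylsilyl)oxy]methyl}-8-methoxy-3-oxo-2,3-dihydro-1,4-benzodioxin-6-yl]prop-2-enoate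
Conditions: Ph3P=CHCO2Me, CH2Cl2, rt
Reagents that add atoms: methyl (triphenylphosphoranylidene)acetate, COC(=O)C=P(c1ccccc1)(c1ccccc1)c1ccccc1
Why: Wittig olefination with a stabilised ylide runs under neutral conditions, so the aryl lactone and the acidic C2–H should survive, and it should give the E enoate.

Step 4
Reactants: 6 lactone enoate
Product: 8 methyl (E)-3-[(2S,3RS)-3-acetoxy-2-{[(tert-butyldiphenylsilyl)oxy]methyl}-8-methoxy-2,3-dihydro-1,4-benzodioxin-6-yl]prop-2-enoate (C3 acetate), via aluminium lactolate 7 (not isolated)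
Conditions: iBu2AlH (1.05 equiv), CH2Cl2, −78 °C; then pyridine, DMAP, Ac2O, −78 to −20 °C
Reagents that add atoms: acetic anhydride, CC(=O)OC(C)=O
Why: One-pot reductive acetylation of a lactone: at −78 °C one equivalent of hydride should add to the aryl-ester carbonyl C3, which is far more electrophilic than the donor-conjugated methyl enoate, and the stable aluminium lactolate is acetylated in the flask to the anomeric-type acetate; C3 forms as an epimer mixture, which the key step makes irrelevant.

Step 5
Reactants: 9 4-bromo-2,6-dimethoxyphenol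
Product: 10 (4-bromo-2,6-dimethoxyphenoxy)(tert-butyl)dimethylsilane
Conditions: TBSCl, imidazole, DMF, rt
Reagents that add atoms: tert-butyl(chloro)dimethylsilane (TBSCl), CC(C)(C)[Si](C)(C)Cl
Why: Silyl ether protection of the phenol, needed so that the aryl bromide can be turned into an organometallic and so that the phenol cannot O-alkylate the C3 bromide.

Step 6
Reactants: 8 C3 acetate; 10 (4-bromo-2,6-dimethoxyphenoxy)(tert-butyl)dimethylsilane
Product: 14 methyl (E)-3-[(2S,3S)-3-[4-(tert-butyldimethylsilyloxy)-3,5-dimethoxyphenyl]-2-{[(tert-butyldiphenylsilyl)oxy]methyl}-8-methoxy-2,3-dihydro-1,4-benzodioxin-6-yl]prop-2-enoate, via C3 bromide 11 (not isolated), via aryl Grignard reagent 12 (not isolated), via arylzinc chloride 13 (not isolated)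
Conditions: (a) 8, Me3SiBr, CH2Cl2, 0 °C to rt, evaporate; (b) 10, Mg, LiCl, THF, rt, then ZnCl2, 0 °C; (c) NiCl2(dme) (10 mol %), 4,4′,4″-tri-tert-butyl-2,2′:6′,2″-terpyridine (15 mol %), THF/DMA, 0 °C to rt
Reagents that add atoms: none
Why: Bromotrimethylsilane should exchange the C3 acetate for bromide as in glycosyl bromide formation, and magnesium insertion into 10 followed by transmetalation with ZnCl2 should give arylzinc 13; monovalent nickel then abstracts the bromine atom of 11 to give a C3 radical stabilised by the lone pair of ring oxygen O4, the aryl-nickel species formed from 13 captures it, and reductive elimination from trivalent aryl(alkyl)nickel forges the bond from ring A to C3. The closest known reaction type is the nickel/terpyridine-catalysed Negishi C-arylation of glycosyl bromides, which runs through the same kind of anomeric radical. No ring is closed in this step. The new stereocentre C3 is controlled by the existing C2 centre: the planar radical is captured and the C–C bond is formed on the face anti to the bulky C2 silyloxymethyl group, which should give the 2,3-trans (2S,3S) product. Because the radical is planar, both C3 epimers of the bromide converge on this product. The step needs diastereoselectivity at C3, site selectivity on ring A and chemoselectivity at C3: the first comes from the C2 substituent, the second from the position of zinc (para to the silyloxy group), and the third from the fact that only C3 carries a weak C–Br bond while the enoate, silyl ethers and methyl ethers are inert to arylzinc reagents.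

Step 7
Reactants: 14 coupled enoate
Product: 15 (E)-3-[(2S,3S)-3-[4-(tert-butyldimethylsilyloxy)-3,5-dimethoxyphenyl]-2-{[(tert-butyldiphenylsilyl)oxy]methyl}-8-methoxy-2,3-dihydro-1,4-benzodioxin-6-yl]prop-2-en-1-ol
Conditions: iBu2AlH (3.5 equiv), CH2Cl2, −78 to −40 °C; Rochelle salt work-up
Reagents that add atoms: none
Why: Ester reduction with iBu2AlH: hydride adds 1,2 to the enoate, which should give the E allylic alcohol without touching the alkene, the silyl ethers or the C3 benzylic ether.

Step 8
Reactants: 15 bis-silyl allylic alcohol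
Product: 16 (E)-3-[(2S,3S)-3-(4-hydroxy-3,5-dimethoxyphenyl)-2-(hydroxymethyl)-8-methoxy-2,3-dihydro-1,4-benzodioxin-6-yl]prop-2-en-1-ol (target, CID11188887)
Conditions: Bu4NF, AcOH, THF, 0 °C to rt
Reagents that add atoms: none
Why: Fluoride-mediated desilylation, buffered with acetic acid so that the freed para-hydroxybenzyl aryl ether and the cinnamyl alcohol meet no strong base, should remove both silyl groups and leave C2 and C3 unchanged.

**Compound list**

1 | methyl (2R)-2,3-dihydroxypropanoate | COC(=O)[C@H](O)CO | starting material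
2 | methyl (2R)-3-[(tert-butyldiphenylsilyl)oxy]-2-hydroxypropanoate | COC(=O)[C@H](O)CO[Si](c1ccccc1)(c1ccccc1)C(C)(C)C | intermediate
3 | 3,4-dihydroxy-5-methoxybenzaldehyde | COc1cc(C=O)cc(O)c1O | starting material
4 | methyl (2S)-3-[(tert-butyldiphenylsilyl)oxy]-2-(4-formyl-2-hydroxy-6-methoxyphenoxy)propanoate (formed in the flask) | COC(=O)[C@@H](Oc1c(O)cc(C=O)cc1OC)CO[Si](c1ccccc1)(c1ccccc1)C(C)(C)C | intermediate
5 | (2S)-2-{[(tert-butyldiphenylsilyl)oxy]methyl}-8-methoxy-3-oxo-2,3-dihydro-1,4-benzodioxine-6-carbaldehyde | O=C1Oc2cc(C=O)cc(OC)c2O[C@H]1CO[Si](c1ccccc1)(c1ccccc1)C(C)(C)C | intermediate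
6 | methyl (E)-3-[(2S)-2-{[(tert-butyldiphenylsilyl)oxy]methyl}-8-methoxy-3-oxo-2,3-dihydro-1,4-benzodioxin-6-yl]prop-2-enoate | O=C1Oc2cc(/C=C/C(=O)OC)cc(OC)c2O[C@H]1CO[Si](c1ccccc1)(c1ccccc1)C(C)(C)C | intermediate
7 | diisobutylaluminium lactolate of 6, O–Al at C3, C3 epimer mixture (formed in the flask) | CC(C)C[Al](CC(C)C)OC1Oc2cc(/C=C/C(=O)OC)cc(OC)c2O[C@H]1CO[Si](c1ccccc1)(c1ccccc1)C(C)(C)C | intermediate
8 | methyl (E)-3-[(2S,3RS)-3-acetoxy-2-{[(tert-butyldiphenylsilyl)oxy]methyl}-8-methoxy-2,3-dihydro-1,4-benzodioxin-6-yl]prop-2-enoate | CC(=O)OC1Oc2cc(/C=C/C(=O)OC)cc(OC)c2O[C@H]1CO[Si](c1ccccc1)(c1ccccc1)C(C)(C)C | intermediate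
9 | 4-bromo-2,6-dimethoxyphenol | COc1cc(Br)cc(OC)c1O | starting material
10 | (4-bromo-2,6-dimethoxyphenoxy)(tert-butyl)dimethylsilane | COc1cc(Br)cc(OC)c1O[Si](C)(C)C(C)(C)C | intermediate
11 | methyl (E)-3-[(2S,3RS)-3-bromo-2-{[(tert-butyldiphenylsilyl)oxy]methyl}-8-methoxy-2,3-dihydro-1,4-benzodioxin-6-yl]prop-2-enoate (formed in the flask) | BrC1Oc2cc(/C=C/C(=O)OC)cc(OC)c2O[C@H]1CO[Si](c1ccccc1)(c1ccccc1)C(C)(C)C | intermediate
12 | [4-(tert-butyldimethylsilyloxy)-3,5-dimethoxyphenyl]magnesium bromide (formed in the flask) | COc1cc([Mg]Br)cc(OC)c1O[Si](C)(C)C(C)(C)C | intermediate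
13 | [4-(tert-butyldimethylsilyloxy)-3,5-dimethoxyphenyl]zinc chloride (formed in the flask) | COc1cc([Zn]Cl)cc(OC)c1O[Si](C)(C)C(C)(C)C | intermediate
14 | methyl (E)-3-[(2S,3S)-3-[4-(tert-butyldimethylsilyloxy)-3,5-dimethoxyphenyl]-2-{[(tert-butyldiphenylsilyl)oxy]methyl}-8-methoxy-2,3-dihydro-1,4-benzodioxin-6-yl]prop-2-enoate | COc1cc([C@@H]2Oc3cc(/C=C/C(=O)OC)cc(OC)c3O[C@H]2CO[Si](c2ccccc2)(c2ccccc2)C(C)(C)C)cc(OC)c1O[Si](C)(C)C(C)(C)C | intermediate
15 | (E)-3-[(2S,3S)-3-[4-(tert-butyldimethylsilyloxy)-3,5-dimethoxyphenyl]-2-{[(tert-butyldiphenylsilyl)oxy]methyl}-8-methoxy-2,3-dihydro-1,4-benzodioxin-6-yl]prop-2-en-1-ol | COc1cc([C@@H]2Oc3cc(/C=C/CO)cc(OC)c3O[C@H]2CO[Si](c2ccccc2)(c2ccccc2)C(C)(C)C)cc(OC)c1O[Si](C)(C)C(C)(C)C | intermediate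
16 | (E)-3-[(2S,3S)-3-(4-hydroxy-3,5-dimethoxyphenyl)-2-(hydroxymethyl)-8-methoxy-2,3-dihydro-1,4-benzodioxin-6-yl]prop-2-en-1-ol | COc1cc([C@@H]2Oc3cc(/C=C/CO)cc(OC)c3O[C@H]2CO)cc(OC)c1O | target

**Step count and risks**

Total steps: 8. Longest linear sequence: 7 steps (steps 1, 2, 3, 4, 6, 7, 8); step 5 is a one-step side branch.

Steps most likely to fail:

Step 6. The C3 bromide may be lost by elimination or ring opening before the radical is captured, or radical capture may show poor facial selectivity. The fallback is ionic and uses classical chemistry. It sets out from lactone 6. Reduction with iBu2AlH (1.05 equiv, CH2Cl2, −78 °C) with aqueous Rochelle-salt work-up and no acetic anhydride should give lactol F1. Addition of aryl Grignard reagent 12 (3 equiv, THF, −78 °C) to its open hydroxy-aldehyde form should give benzylic alcohol F2 as a mixture of carbinol epimers. Catalytic BF3·OEt2 (CH2Cl2, −20 °C) should ionise the electron-rich benzylic alcohol, and the ring B phenol O4–H should close ring C under thermodynamic control to the 2,3-trans ether, which is compound 14, where the route is rejoined.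

Step 2. Etherification may discriminate poorly between the two phenolic hydroxyl groups of 3 (O1 versus O4 alkylation). The fallback masks O4 as a bromide. It sets out from 2 and commercial 5-bromovanillin (3-bromo-4-hydroxy-5-methoxybenzaldehyde), which has a single phenol. Mitsunobu reaction (PPh3, DIAD, THF) should give aryl ether F3 with the same inversion. Miyaura borylation (B2pin2, Pd(dppf)Cl2, KOAc, dioxane, 80 °C) should give pinacol boronate F4. Oxidation (NaBO3·4H2O, THF/H2O, rt) should give phenol 4, which lactonises (CSA, toluene, 60 °C) to 5, where the route is rejoined.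

Step 4. Over-reduction may occur through opening of the aluminium lactolate to the aldehyde and a second hydride delivery, or the hydride may attack the enoate. The fallback accepts full reduction and re-oxidises. It sets out from 6. NaBH4 (THF/MeOH, 0 °C), which reduces aryl esters but should leave the methyl enoate, should give phenol alcohol F5. Parikh–Doering oxidation (SO3·pyridine, DMSO, iPr2NEt, CH2Cl2, 0 °C) should oxidise the primary alcohol, and the product should exist ring-closed on O4 as lactol F1. Acetylation (Ac2O, pyridine, DMAP, CH2Cl2) should give 8, where the route is rejoined.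

**Further compounds**

F1 | step 6 | methyl (E)-3-[(2S,3RS)-3-hydroxy-2-{[(tert-butyldiphenylsilyl)oxy]methyl}-8-methoxy-2,3-dihydro-1,4-benzodioxin-6-yl]prop-2-enoate (lactol) | OC1Oc2cc(/C=C/C(=O)OC)cc(OC)c2O[C@H]1CO[Si](c1ccccc1)(c1ccccc1)C(C)(C)C
F2 | step 6 | methyl (E)-3-[4-{[(1RS,2S)-1-[4-(tert-butyldimethylsilyloxy)-3,5-dimethoxyphenyl]-3-[(tert-butyldiphenylsilyl)oxy]-1-hydroxypropan-2-yl]oxy}-3-hydroxy-5-methoxyphenyl]prop-2-enoate | COC(=O)/C=C/c1cc(O)c(O[C@H](C(O)c2cc(OC)c(O[Si](C)(C)C(C)(C)C)c(OC)c2)CO[Si](c2ccccc2)(c2ccccc2)C(C)(C)C)c(OC)c1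
F3 | step 2 | methyl (2S)-2-(2-bromo-4-formyl-6-methoxyphenoxy)-3-[(tert-butyldiphenylsilyl)oxy]propanoate | COC(=O)[C@@H](Oc1c(Br)cc(C=O)cc1OC)CO[Si](c1ccccc1)(c1ccccc1)C(C)(C)C
F4 | step 2 | methyl (2S)-3-[(tert-butyldiphenylsilyl)oxy]-2-[4-formyl-2-methoxy-6-(4,4,5,5-tetramethyl-1,3,2-dioxaborolan-2-yl)phenoxy]propanoate | COC(=O)[C@@H](Oc1c(B2OC(C)(C)C(C)(C)O2)cc(C=O)cc1OC)CO[Si](c1ccccc1)(c1ccccc1)C(C)(C)C
F5 | step 4 | methyl (E)-3-[3-hydroxy-4-{[(2R)-1-[(tert-butyldiphenylsilyl)oxy]-3-hydroxypropan-2-yl]oxy}-5-methoxyphenyl]prop-2-enoate | COC(=O)/C=C/c1cc(O)c(O[C@H](CO)CO[Si](c2ccccc2)(c2ccccc2)C(C)(C)C)c(OC)c1
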